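Assumption: the target has no stereocentre or other stereo-element. It is achiral, so there is no enantiomer to select, and the SMILES is taken as the full structure.

**Retrosynthetic overview**
1. Target 11 is cut at the depside acyl C–O bond. This gives a ring A acyl donor (para-oxoketene 9, from unprotected acid 6) and the ring B 4-phenoxide (dianion 8 of unprotected acid 3).
2. Acid 6 comes from 3 by benzyl masking of CO2H and 4-OH, 2-O-methylation, and one hydrogenolysis that removes both benzyl groups.
3. Acid 3 comes from 5-propylresorcinol 1 by ortho-carboxylation.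
4. No ring is built. Both benzene rings come from 1: ring B is 3 as made, and ring A is 3 after O-differentiation.

**Step 1**
Reactants: 1 5-propylbenzene-1,3-diol (divarinol)
Product: 3 2,4-dihydroxy-6-propylbenzoic acid, via magnesium 4-hydroxy-2-oxido-6-propylbenzoate 2 (not isolated)
Conditions: MeOMgOCO2Me (2 M in DMF, 6 equiv), 120 °C, 3 h, N2; then ice-cold 2 M HCl; acid taken out through aq. NaHCO3 and re-acidified below 10 °C
Reagents that add atoms: methoxymagnesium methyl carbonate MeOMgOCO2Me, C[O-].COC(=O)[O-].[Mg+2]
Why: Kolbe–Schmitt-type ortho-carboxylation with the Stiles reagent; magnesium bound to the phenoxide delivers CO2 to the carbon ortho to one OH and para to the other, the reversible reaction is pulled forward by the six-membered chelate 2, and no stereocentre is formed.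

**Step 2**
Reactants: 3 2,4-dihydroxy-6-propylbenzoic acid
Product: 5 benzyl 4-(benzyloxy)-2-methoxy-6-propylbenzoate, via benzyl 4-(benzyloxy)-2-hydroxy-6-propylbenzoate 4 (not isolated)
Conditions: K2CO3 (4 equiv), BnBr (2.05 equiv), DMF, 23 °C, 16 h; then MeI (3 equiv), 50 °C, 12 h, same flask
Reagents that add atoms: benzyl bromide, BrCc1ccccc1; iodomethane, CI
Why: Carboxylate SN2 and Williamson alkylations ranked by acidity; CO2H and the free 4-OH are benzylated at room temperature, while the 2-OH is held in a hydrogen bond to the ester C=O and reacts only with the small, excess MeI on warming; no stereocentre is formed.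

**Step 3**
Reactants: 5 benzyl 4-(benzyloxy)-2-methoxy-6-propylbenzoate
Product: 6 4-hydroxy-2-methoxy-6-propylbenzoic acid
Conditions: H2 (1 atm), 10% Pd/C, EtOAc, 23 °C, 3 h; filter, evaporate below 30 °C
Reagents that add atoms: none
Why: Catalytic hydrogenolysis cleaves both benzylic C–O bonds (ester and aryl ether) in one neutral operation, which avoids saponifying a di-ortho-substituted ester and leaves the aryl methyl ether and the easily decarboxylated acid intact.

**Step 4**
Reactants: 6 4-hydroxy-2-methoxy-6-propylbenzoic acid; 3 2,4-dihydroxy-6-propylbenzoic acid (3.0 equiv, excess recovered)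
Product: 11 2-hydroxy-4-[(4-hydroxy-2-methoxy-6-propylbenzoyl)oxy]-6-propylbenzoic acid (target), via 4-hydroxy-2-methoxy-6-propylbenzoyl chloride 7 (not isolated), via dipotassium 2-hydroxy-4-oxido-6-propylbenzoate 8 (not isolated), via para-oxoketene 9 (not isolated), via dipotassium 2-hydroxy-4-[(2-methoxy-4-oxido-6-propylbenzoyl)oxy]-6-propylbenzoate 10 (not isolated)
Conditions: 6, Me2C=C(Cl)NMe2 (1.05 equiv), THF, 0 °C, 1 h; separately 3 (3.0 equiv), KOt-Bu (5.9 equiv), dry amine-free DMF, 0 °C; first solution added to the second over 3 h at −20 °C; then cold 1 M HCl, EtOAc; silica (hexane/EtOAc/1% AcOH), 3 recovered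
Reagents that add atoms: none
Why: Proposed new method: the α-chloroenamine converts the CO2H of 6 into acid chloride 7 under neutral conditions, where the un-ionised 4-OH is not a nucleophile; each drop of 7 that meets basic 8 is deprotonated at 4-OH and loses chloride at once (E1cB, 1,6-elimination of HCl) to give the linear para-oxoketene 9, whose acyl carbon is no longer shielded by the two ortho groups; 9 is captured at oxygen by the most basic and most abundant nucleophile present, the 4-phenoxide of 8, because the para carboxylate of 8 is not electron-withdrawing, its 2-OH stays locked in the salicylate hydrogen bond, and capture by its carboxylate is reversible since the mixed anhydride re-ionises to 9; self-condensation of ring A is suppressed because 7 never accumulates as a phenoxide under slow addition, and because the ring A phenoxide of 10 lies para to an ester and is therefore the weaker nucleophile, and acyl-transfer equilibria favour the ester of the more basic phenoxide (statistical worst case about 55–60% on 6, expected higher); the closest known reaction types are the dissociative E1cB acyl transfer of aryl 4-hydroxybenzoates through para-oxoketenes (known only as a hydrolysis and aminolysis mechanism), ketene–phenol esterification, and Schotten–Baumann depside coupling of O-protected aroyl chlorides; what is new is the preparative cross-coupling of two fully unprotected hydroxybenzoic acids; no stereocentre is formed.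

**Compound list**
1 | 5-propylbenzene-1,3-diol (divarinol, bulk intermediate) | CCCc1cc(O)cc(O)c1 | starting material
2 | magnesium 4-hydroxy-2-oxido-6-propylbenzoate (chelate) | CCCc1cc(O)cc([O-])c1C(=O)[O-].[Mg+2] | intermediate
3 | 2,4-dihydroxy-6-propylbenzoic acid (divarinolic acid) | CCCc1cc(O)cc(O)c1C(=O)O | intermediate
4 | benzyl 4-(benzyloxy)-2-hydroxy-6-propylbenzoate | CCCc1cc(OCc2ccccc2)cc(O)c1C(=O)OCc1ccccc1 | intermediate
5 | benzyl 4-(benzyloxy)-2-methoxy-6-propylbenzoate | CCCc1cc(OCc2ccccc2)cc(OC)c1C(=O)OCc1ccccc1 | intermediate
6 | 4-hydroxy-2-methoxy-6-propylbenzoic acid | CCCc1cc(O)cc(OC)c1C(=O)O | intermediate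
7 | 4-hydroxy-2-methoxy-6-propylbenzoyl chloride | CCCc1cc(O)cc(OC)c1C(=O)Cl | intermediate
8 | dipotassium 2-hydroxy-4-oxido-6-propylbenzoate | CCCc1cc([O-])cc(O)c1C(=O)[O-].[K+].[K+] | intermediate
9 | 3-methoxy-4-(oxomethylidene)-5-propylcyclohexa-2,5-dien-1-one (para-oxoketene) | CCCC1=CC(=O)C=C(OC)C1=C=O | intermediate
10 | dipotassium 2-hydroxy-4-[(2-methoxy-4-oxido-6-propylbenzoyl)oxy]-6-propylbenzoate | CCCc1cc(OC(=O)c2c(CCC)cc([O-])cc2OC)cc(O)c1C(=O)[O-].[K+].[K+] | intermediate
11 | 2-hydroxy-4-[(4-hydroxy-2-methoxy-6-propylbenzoyl)oxy]-6-propylbenzoic acid | CCCc1cc(OC(=O)c2c(CCC)cc(O)cc2OC)cc(O)c1C(=O)O | target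

**Totals**
- Total step count: 4.
- Longest linear sequence: 4 (1 → 3 → 5 → 6 → 11). Compound 3 is used twice, as the precursor of ring A and as ring B.
- Compound 3 is also sold; buying it would remove step 1.

**Steps most likely to fail**

*Step 4 (the proposed new step).*
- Risks: oligodepsides from acylation of ring A phenoxides, loss of 9 to adventitious water, and limited lifetime of 7.
- The fallback uses known chemistry. It sets out from 5 and 3 and comes back at 11.
- Compound 5 is saponified with KOH in DMSO/H2O at 90 °C to 4-(benzyloxy)-2-methoxy-6-propylbenzoic acid F1.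
- Compound 3 is esterified with BnBr and KHCO3 in DMF to benzyl 2,4-dihydroxy-6-propylbenzoate F2.
- The two are condensed with (CF3CO)2O in toluene at 23 °C. This is the classical depside condensation through the mixed anhydride and acylium ion, and only the non-chelated 4-OH reacts. It gives benzyl 4-{[4-(benzyloxy)-2-methoxy-6-propylbenzoyl]oxy}-2-hydroxy-6-propylbenzoate F3.
- H2 over 10% Pd/C in EtOAc then gives 11.

*Step 1.*
- Risks: competing carboxylation between the two hydroxyls (the 2,6-dihydroxy-4-propyl isomer), incomplete conversion, and decarboxylation on work-up.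
- The fallback sets out from 1 and comes back at 3. It replaces CO2 transfer by formylation and oxidation.
- Vilsmeier–Haack reaction (POCl3, DMF, 0 to 23 °C, aqueous hydrolysis) gives 2,4-dihydroxy-6-propylbenzaldehyde F4. The regiochemistry is secure for 5-alkylresorcinols.
- Chlorite oxidation (NaClO2, NaH2PO4, DMSO/H2O, 10 °C, with DMSO as hypochlorite scavenger) then gives 3.

*Step 2.*
- Risks: partial benzylation of the 2-OH, or methylation of a 4-OH that was not yet benzylated. Either gives ethers that cannot be corrected later.
- The fallback sets out from 3 and comes back at 6, bypassing 5 and step 3. It uses acyl masking and hydrolysis in place of benzyl masking and hydrogenolysis.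
- MeI and KHCO3 in DMF give methyl 2,4-dihydroxy-6-propylbenzoate F5.
- Pivaloyl chloride and Et3N in CH2Cl2 at 0 °C acylate only the free 4-OH, giving methyl 4-[(2,2-dimethylpropanoyl)oxy]-2-hydroxy-6-propylbenzoate F6.
- MeI and K2CO3 in refluxing acetone give methyl 4-[(2,2-dimethylpropanoyl)oxy]-2-methoxy-6-propylbenzoate F7.
- KOH in DMSO/H2O at 100 °C, followed by cold acidification, cleaves both esters to give 6.

**Further compounds**
F1 | step 4 | 4-(benzyloxy)-2-methoxy-6-propylbenzoic acid | CCCc1cc(OCc2ccccc2)cc(OC)c1C(=O)O
F2 | step 4 | benzyl 2,4-dihydroxy-6-propylbenzoate | CCCc1cc(O)cc(O)c1C(=O)OCc1ccccc1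
F3 | step 4 | benzyl 4-{[4-(benzyloxy)-2-methoxy-6-propylbenzoyl]oxy}-2-hydroxy-6-propylbenzoate | CCCc1cc(OC(=O)c2c(CCC)cc(OCc3ccccc3)cc2OC)cc(O)c1C(=O)OCc1ccccc1
F4 | step 1 | 2,4-dihydroxy-6-propylbenzaldehyde | CCCc1cc(O)cc(O)c1C=O
F5 | step 2 | methyl 2,4-dihydroxy-6-propylbenzoate | CCCc1cc(O)cc(O)c1C(=O)OC
F6 | step 2 | methyl 4-[(2,2-dimethylpropanoyl)oxy]-2-hydroxy-6-propylbenzoate | CCCc1cc(OC(=O)C(C)(C)C)cc(O)c1C(=O)OC
F7 | step 2 | methyl 4-[(2,2-dimethylpropanoyl)oxy]-2-methoxy-6-propylbenzoate | CCCc1cc(OC(=O)C(C)(C)C)cc(OC)c1C(=O)OC
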